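The ratio of L to D is 0.900 equiv, less than one, in every flask below, and I had to settle whether the next run should change that ratio or the heat.

    L + E ⇌ L.E, settled at all times (K1 = 260 M⁻¹, ΔH1 = 6.00 kJ mol⁻¹)
    D.L → E (k2 = 16 s⁻¹, Ea2 = 81.0 kJ mol⁻¹)
    D + L ⇌ D.L, settled at all times (K3 = 1200 M⁻¹, ΔH3 = −17.0 kJ mol⁻¹)
    2 D → D2 (k4 = 34 M⁻¹ s⁻¹, Ea4 = 59.0 kJ mol⁻¹)
    (constants at 110 °C)

common to all: D 5.0 mM; L 0.900 equiv; time 4.0 s
- midnight: temperature 110 °C
- dawn: temperature 125 °C
- summer: at 110 °C until 1.2 s, from then on at 140 °C
- noon: temperature 140 °C

* the flask with the highest amount of E, in percent of the D charged ("all alike" if they lie within 1.5 percentage points) (midnight / dawn / summer / noon / all alike)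
* final E, as a percentage of the D charged, in midnight
* final E, as a percentage of the D charged, in dawn
* final E, as a percentage of the D charged, in summer
* final E, as a percentage of the D charged, in noon

- in percentages every species weighs as the D in it: one D2 counts as two
- for E the L.E is counted in
- a doubled species enters its step squared and goes two at a time
- the constants hold at 110 °C; other temperatures follow from the activation energies and enthalpies

**The ceiling.** Each turn through D.L takes one L and one D and gives one E, so L was the limiting reagent. I took the L charge over the D charge, 90.0%, and called it the L ceiling: the fraction of the D charged that can become E. That left an excess of D of 10.0%, the part of the charge beyond the ceiling.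

**The last L.** The ceiling is reached only if the last L gets through within the time, so I reckoned that tail for midnight. Near the end E hardly moves and D moves slowly, so as an estimate I froze D at the excess and E at the ceiling. On that estimate free L, D.L and L.E stand in the proportion one to 0.600 to 1.17. Since the share in D.L goes on to E, I reckoned for the remaining L a half-life of 0.200 s, much shorter than the 4.0 s allowed, which gives 20.0 half-lives.

**The race.** D at its full charge has a half-life of 2.94 s by dimerisation, longer than that tail, and it lengthens as D falls. From midnight to noon, the step from D.L to E speeds up by a factor of 6.3, more than the dimerisation at 3.8, but K3 falls with heat, so I took the lead of that step as smaller than these two factors show. The ceiling has neither heat nor time in it. I therefore committed to E at 90.0% in each flask, and to keeping the next run at 110 °C and moving the L charge if more E is wanted.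

**The result.** The forecast gave 90%, 90%, 90% and 90%, all alike, “whatever the temperature profile”. The simulation gave 90.0%, 90.0%, 90.0% and 90.0% for midnight, dawn, summer and noon, so the flasks are all alike, at the ceiling of 90.0%. The consumption of L is the main reason: without it, midnight gave >99.9% in place of 90.0%, while removing the dimerisation changed nothing there. A flask like dawn with 0.230 equiv of L has a ceiling of 23.0%, and it ended with E at 23.0%.

The constants used here were chosen freely.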